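The plan rests on cutting C2–C3 of the pyran ring C. C4 is raised for a time to a ketone. C3, flanked by ring B and C4=O, then becomes a carbon acid lying 1,5 to the phenol O1 on C8a of ring A. The key step stitches this O,C-dinucleophile with CH2I2 in one operation: O1 is alkylated first, then the C3 enolate attacks the iodomethyl ether carbon C2 and closes ring C. Its precursor is an open 2-hydroxydeoxybenzoin from a ketone α-arylation. The same ketone keeps C3 epimerisable, so transfer hydrogenation under dynamic kinetic resolution sets (3S). One hydrogenolysis then removes the C4 oxygen and both benzyl groups.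

Key step: step 9

Remark: isoflavan numbering is used (O1, C2, C3, C4, C4a, C5–C8, C8a in rings C and A; primed atoms in ring B), and the stereocentre of the target SMILES is read as (3S).

Step 1
Reactants: 1 2-methoxybenzene-1,3-diol (2-methoxyresorcinol)
Product: 2 1-(2,4-dihydroxy-3-methoxyphenyl)ethan-1-one
Conditions: AcOH (1.2 equiv), BF3·OEt2, 85 °C; then aq. NaOAc
Reagents that add atoms: acetic acid, CC(=O)O
Why: Nencki-type Friedel–Crafts acylation, in which the two positions ortho/para to the hydroxyl groups of the symmetric diol are equivalent, so a single ketone stabilised by the hydrogen bond to the 2-OH should form.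

Step 2
Reactants: 2 1-(2,4-dihydroxy-3-methoxyphenyl)ethan-1-one
Product: 3 1-[2,4-bis(benzyloxy)-3-methoxyphenyl]ethan-1-one
Conditions: BnBr (2.4 equiv), K2CO3 (3 equiv), DMF, 70 °C
Reagents that add atoms: benzyl bromide, BrCc1ccccc1
Why: Double Williamson etherification, run warm in DMF because the 2-OH is chelated to the ketone and flanked by the methoxy group.

Step 3
Reactants: 4 2,6-dimethoxyphenol
Product: 5 2-(benzyloxy)-1,3-dimethoxybenzene
Conditions: BnBr (1.1 equiv), K2CO3, DMF, 50 °C
Reagents that add atoms: benzyl bromide, BrCc1ccccc1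
Why: Williamson etherification masks the future 3'-OH as an ether that hydrogenolysis removes at the end.

Step 4
Reactants: 5 2-(benzyloxy)-1,3-dimethoxybenzene
Product: 6 3-(benzyloxy)-1,5-dibromo-2,4-dimethoxybenzene
Conditions: NBS (2.05 equiv), MeCN, 0 °C to rt, dark
Reagents that add atoms: N-bromosuccinimide, O=C1CCC(=O)N1Br
Why: Electrophilic aromatic bromination, in which both methoxy groups direct ortho/para to the same two equivalent positions while the third free position is meta to both, so the symmetric dibromide should result.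

Step 5
Reactants: 6 3-(benzyloxy)-1,5-dibromo-2,4-dimethoxybenzene
Product: 9 3-(benzyloxy)-5-bromo-2,4-dimethoxyphenol, via aryllithium 7 (not isolated), via dimethyl arylboronate 8 (not isolated)
Conditions: n-BuLi (1.0 equiv), THF, −78 °C; B(OMe)3, −78 °C to rt; AcOH, 30% aq. H2O2, 0 °C to rt
Reagents that add atoms: hydrogen peroxide, OO
Why: Bromine–lithium exchange with one equivalent of n-BuLi desymmetrises the two equivalent C–Br bonds, and borylation followed by peroxide oxidation (1,2-aryl shift from boron to oxygen) turns the lithiated carbon into the phenol.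

Step 6
Reactants: 9 3-(benzyloxy)-5-bromo-2,4-dimethoxyphenol
Product: 10 3-(benzyloxy)-1-bromo-2,4,5-trimethoxybenzene
Conditions: MeI (1.5 equiv), K2CO3, acetone, reflux
Reagents that add atoms: iodomethane, CI
Why: Williamson methylation completes the oxygenation pattern of ring B with no regiochemical ambiguity.

Step 7
Reactants: 3 1-[2,4-bis(benzyloxy)-3-methoxyphenyl]ethan-1-one; 10 3-(benzyloxy)-1-bromo-2,4,5-trimethoxybenzene
Product: 11 1-[2,4-bis(benzyloxy)-3-methoxyphenyl]-2-[3-(benzyloxy)-2,4,5-trimethoxyphenyl]ethan-1-one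
Conditions: Pd2(dba)3 (1.5 mol %), XPhos (6 mol %), NaOt-Bu (2.2 equiv), toluene, 80 °C
Reagents that add atoms: none
Why: Buchwald–Hartwig-type palladium-catalysed ketone α-arylation, in which the bulky electron-rich phosphine allows oxidative addition of the electron-rich bromide and the more acidic, hindered product enolate resists a second arylation.

Step 8
Reactants: 11 1-[2,4-bis(benzyloxy)-3-methoxyphenyl]-2-[3-(benzyloxy)-2,4,5-trimethoxyphenyl]ethan-1-one
Product: 12 1-[4-(benzyloxy)-2-hydroxy-3-methoxyphenyl]-2-[3-(benzyloxy)-2,4,5-trimethoxyphenyl]ethan-1-one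
Conditions: MgBr2·OEt2 (3 equiv), toluene–Et2O, 75 °C; then 1 M HCl
Reagents that add atoms: none
Why: Chelation-controlled ether cleavage, in which magnesium binds the carbonyl oxygen and the ortho benzyloxy oxygen in a six-membered chelate, so bromide should dealkylate only this benzyl ether and leave those on the future C7 and C3' alone.

Step 9
Reactants: 12 1-[4-(benzyloxy)-2-hydroxy-3-methoxyphenyl]-2-[3-(benzyloxy)-2,4,5-trimethoxyphenyl]ethan-1-one
Product: 14 rac-7-(benzyloxy)-3-[3-(benzyloxy)-2,4,5-trimethoxyphenyl]-8-methoxychroman-4-one, via iodomethyl ether 13 (not isolated)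
Conditions: CH2I2 (2 equiv), K2CO3 (4 equiv), acetone (0.02 M), reflux, slow addition of 12
Reagents that add atoms: diiodomethane, ICI
Why: Carbonate first ionises only the chelated C8a–OH, which is several pK units more acidic than C3–H, and this phenoxide displaces one iodide of CH2I2 to give the iodomethyl ether 13, so O1–C2 is in place before any carbon nucleophile exists. The C4 ketone and ring B then make C3–H acidic enough for carbonate, and the aryl-conjugated Z-enolate attacks the α-iodo ether carbon C2 (SN2 with strong oxocarbenium character), which forms C2–C3 and closes ring C. The reaction type is the classical bis-alkylation of a 1,5-O,C-dinucleophile by a dihalomethane, that is phenol O-alkylation followed by intramolecular enolate C-alkylation with an α-halo ether, known for 2-hydroxydeoxybenzoins. The closure is 6-(enolendo)-exo-tet, allowed for six-membered rings, and it is helped by the flanking 8-OMe and acyl groups, which turn the O1–C2 bond out of the plane of ring A and over the π face of C3. C3 is formed racemic on purpose, since it stays epimerisable next to C4=O and is resolved dynamically in step 10. The step needs C- over O-closure, favoured by the soft conjugated potassium enolate in a weakly polar medium, and intra- over intermolecular alkylation, secured by dilution, slow addition and benzylation of every other phenol.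

Step 10
Reactants: 14 rac-7-(benzyloxy)-3-[3-(benzyloxy)-2,4,5-trimethoxyphenyl]-8-methoxychroman-4-one
Product: 15 (3S,4S)-7-(benzyloxy)-3-[3-(benzyloxy)-2,4,5-trimethoxyphenyl]-8-methoxychroman-4-ol (cis)
Conditions: RuCl[(S,S)-TsDPEN](p-cymene) (2 mol %), HCO2H–Et3N (1:1), EtOAc, 40 °C
Reagents that add atoms: none
Why: Noyori–Ikariya asymmetric transfer hydrogenation with dynamic kinetic resolution, in which Et3N racemises C3 through the enol faster than reduction, the (S,S) catalyst should give (4S) as with other benzo-fused aryl ketones, and only the enantiomer whose ring B lies away from the incoming hydride is reduced, which fixes the cis-(3S,4S) pair.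

Step 11
Reactants: 15 (3S,4S)-7-(benzyloxy)-3-[3-(benzyloxy)-2,4,5-trimethoxyphenyl]-8-methoxychroman-4-ol
Product: 16 (3S)-3-(3-hydroxy-2,4,5-trimethoxyphenyl)-8-methoxychroman-7-ol (target)
Conditions: H2 (1 atm), 10% Pd/C, EtOH–AcOH (20:1), rt
Reagents that add atoms: none
Why: Heterogeneous hydrogenolysis should cleave both O-benzyl groups and the doubly activated benzylic C4–OH (para to the 7-oxygen, ortho to O1), while C3 is not touched and keeps its (S) configuration.

Compound list
1 | 2-methoxybenzene-1,3-diol | COc1c(O)cccc1O | starting material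
2 | 1-(2,4-dihydroxy-3-methoxyphenyl)ethan-1-one | CC(=O)c1ccc(O)c(OC)c1O | intermediate
3 | 1-[2,4-bis(benzyloxy)-3-methoxyphenyl]ethan-1-one | CC(=O)c1ccc(OCc2ccccc2)c(OC)c1OCc1ccccc1 | intermediate
4 | 2,6-dimethoxyphenol | COc1cccc(OC)c1O | starting material
5 | 2-(benzyloxy)-1,3-dimethoxybenzene | COc1cccc(OC)c1OCc1ccccc1 | intermediate
6 | 3-(benzyloxy)-1,5-dibromo-2,4-dimethoxybenzene | COc1c(Br)cc(Br)c(OC)c1OCc1ccccc1 | intermediate
7 | [3-(benzyloxy)-5-bromo-2,4-dimethoxyphenyl]lithium (not isolated) | [Li]c1cc(Br)c(OC)c(OCc2ccccc2)c1OC | intermediate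
8 | dimethyl [3-(benzyloxy)-5-bromo-2,4-dimethoxyphenyl]boronate (not isolated) | COB(OC)c1cc(Br)c(OC)c(OCc2ccccc2)c1OC | intermediate
9 | 3-(benzyloxy)-5-bromo-2,4-dimethoxyphenol | COc1c(O)cc(Br)c(OC)c1OCc1ccccc1 | intermediate
10 | 3-(benzyloxy)-1-bromo-2,4,5-trimethoxybenzene | COc1cc(Br)c(OC)c(OCc2ccccc2)c1OC | intermediate
11 | 1-[2,4-bis(benzyloxy)-3-methoxyphenyl]-2-[3-(benzyloxy)-2,4,5-trimethoxyphenyl]ethan-1-one | O=C(Cc1cc(OC)c(OC)c(OCc2ccccc2)c1OC)c1ccc(OCc2ccccc2)c(OC)c1OCc1ccccc1 | intermediate
12 | 1-[4-(benzyloxy)-2-hydroxy-3-methoxyphenyl]-2-[3-(benzyloxy)-2,4,5-trimethoxyphenyl]ethan-1-one | O=C(Cc1cc(OC)c(OC)c(OCc2ccccc2)c1OC)c1ccc(OCc2ccccc2)c(OC)c1O | intermediate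
13 | 1-[4-(benzyloxy)-2-(iodomethoxy)-3-methoxyphenyl]-2-[3-(benzyloxy)-2,4,5-trimethoxyphenyl]ethan-1-one (not isolated) | O=C(Cc1cc(OC)c(OC)c(OCc2ccccc2)c1OC)c1ccc(OCc2ccccc2)c(OC)c1OCI | intermediate
14 | rac-7-(benzyloxy)-3-[3-(benzyloxy)-2,4,5-trimethoxyphenyl]-8-methoxychroman-4-one (racemate, C3 labile) | O=C1c2ccc(OCc3ccccc3)c(OC)c2OCC1c1cc(OC)c(OC)c(OCc2ccccc2)c1OC | intermediate
15 | (3S,4S)-7-(benzyloxy)-3-[3-(benzyloxy)-2,4,5-trimethoxyphenyl]-8-methoxychroman-4-ol | O[C@H]1[C@@H](c2cc(OC)c(OC)c(OCc3ccccc3)c2OC)COc2c(OC)c(OCc3ccccc3)ccc21 | intermediate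
16 | (3S)-3-(3-hydroxy-2,4,5-trimethoxyphenyl)-8-methoxychroman-7-ol | COc1cc([C@H]2COc3c(ccc(O)c3OC)C2)c(OC)c(O)c1OC | target

Total step count: 11. Longest linear sequence: 9 steps (steps 3 to 11, from 4 to 16).

Steps most likely to fail

1. Step 9 (key step). The ring may close through the enolate oxygen instead of C3, or two phenoxides may be bridged by the methylene unit.
   - The fallback sets out from 12 and makes the O-closure the intended event.
   - BrCH2Cl and Cs2CO3 in DMF at 80 °C should give the enol acetal (Z)-7-(benzyloxy)-4-[3-(benzyloxy)-2,4,5-trimethoxybenzylidene]-8-methoxy-4H-1,3-benzodioxine F1. In it, C2 is held by a temporary C2–O–C4 bridge.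
   - Me2AlCl in CH2Cl2 (−78 to 0 °C) then triggers a Petasis–Ferrier rearrangement: the acetal ionises to the aluminium enolate/aryloxycarbenium pair, which recombines at carbon.
   - This again closes ring C at C2–C3 and comes back to the route at 14.

2. Step 11. Enantiomeric purity may erode if the benzylic alcohol dehydrates under acid to the achiral isoflav-3-ene. The same loss follows if the quinone methide formed after loss of the 7-O-benzyl group tautomerises before hydrogen is taken up.
   - The fallback sets out from 15 and replaces ionic C4–O cleavage by a radical one that cannot involve C3.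
   - NaH, CS2 and MeI in THF should give O-[(3S,4S)-7-(benzyloxy)-3-[3-(benzyloxy)-2,4,5-trimethoxyphenyl]-8-methoxychroman-4-yl] S-methyl dithiocarbonate F2. Its cis geometry places C3–H anti to the xanthate and so blocks a Chugaev syn-elimination.
   - Bu3SnH and AIBN in toluene at 80 °C (Barton–McCombie deoxygenation) should give (3S)-7-(benzyloxy)-3-[3-(benzyloxy)-2,4,5-trimethoxyphenyl]-8-methoxychromane F3.
   - Neutral hydrogenolysis (H2, Pd/C, EtOAc–EtOH) comes back to the route at 16.

3. Step 8. Chemoselectivity may be lost, either through sluggish cleavage of the crowded 2-O-benzyl group or through concurrent loss of the other benzyl ethers.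
   - The fallback sets out from 2 and uses orthogonal protection instead of selective deprotection.
   - BnBr (1.05 equiv) and K2CO3 in acetone should alkylate only the non-chelated 4-OH to give 1-[4-(benzyloxy)-2-hydroxy-3-methoxyphenyl]ethan-1-one F4.
   - MOMCl and NaH in DMF should give 1-[4-(benzyloxy)-3-methoxy-2-(methoxymethoxy)phenyl]ethan-1-one F5.
   - The α-arylation of step 7 with 10 should give 1-[4-(benzyloxy)-3-methoxy-2-(methoxymethoxy)phenyl]-2-[3-(benzyloxy)-2,4,5-trimethoxyphenyl]ethan-1-one F6.
   - HCl in MeOH at 40 °C removes the acetal and comes back to the route at 12.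

Further compounds
F1 | step 9 | (Z)-7-(benzyloxy)-4-[3-(benzyloxy)-2,4,5-trimethoxybenzylidene]-8-methoxy-4H-1,3-benzodioxine | COc1c(OCc2ccccc2)ccc2c1OCO/C2=C\c1cc(OC)c(OC)c(OCc2ccccc2)c1OC
F2 | step 11 | O-[(3S,4S)-7-(benzyloxy)-3-[3-(benzyloxy)-2,4,5-trimethoxyphenyl]-8-methoxychroman-4-yl] S-methyl dithiocarbonate | CSC(=S)O[C@H]1[C@@H](c2cc(OC)c(OC)c(OCc3ccccc3)c2OC)COc2c(OC)c(OCc3ccccc3)ccc21
F3 | step 11 | (3S)-7-(benzyloxy)-3-[3-(benzyloxy)-2,4,5-trimethoxyphenyl]-8-methoxychromane | COc1cc([C@H]2COc3c(ccc(OCc4ccccc4)c3OC)C2)c(OC)c(OCc2ccccc2)c1OC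
F4 | step 8 | 1-[4-(benzyloxy)-2-hydroxy-3-methoxyphenyl]ethan-1-one | CC(=O)c1ccc(OCc2ccccc2)c(OC)c1O
F5 | step 8 | 1-[4-(benzyloxy)-3-methoxy-2-(methoxymethoxy)phenyl]ethan-1-one | CC(=O)c1ccc(OCc2ccccc2)c(OC)c1OCOC
F6 | step 8 | 1-[4-(benzyloxy)-3-methoxy-2-(methoxymethoxy)phenyl]-2-[3-(benzyloxy)-2,4,5-trimethoxyphenyl]ethan-1-one | O=C(Cc1cc(OC)c(OC)c(OCc2ccccc2)c1OC)c1ccc(OCc2ccccc2)c(OC)c1OCOC
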